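The flask starts slowly: the elm run makes target at 0.00125 M min⁻¹ over the first 1.6 min, but at 0.00245 M min⁻¹ between 3.6 min and 8.0 min, which is faster.

| flask | starting material | partner | time |
|---|---|---|---|
| elm | 0.150 M | 0.450 M |  |
| oak | 0.220 M | 0.450 M |  |
| maple | 0.150 M | 0.680 M |  |
| cedar | 0.0750 M | 0.900 M | 40 min |

- elm run (time / min: [target] / M): 1.6: 0.0020; 3.6: 0.0053; 8.0: 0.0161; 18: 0.0357; 40: 0.0703
- oak run (time / min: [target] / M): 1.6: 0.0025; 3.6: 0.0076; 8.0: 0.0220; 18: 0.0516; 40: 0.1001
- maple run (time / min: [target] / M): 1.6: 0.0012; 3.6: 0.0066; 8.0: 0.0181; 18: 0.0405; 40: 0.0785

(standard deviation of a reading: 4 × 10⁻⁴ M)

- Overall: starting material + partner -> target.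
- Constant volume, constant temperature.
- A reading of a species includes what of it is bound.
- "The second partner" is partner.
- An order is taken over about fifteen percent of the charge, up and down.

- the power of [starting material] that the first rate follows, about the charge of the elm run; measure it at two percent of starting material made into target (one fixed amount of target, the same in the runs compared)
- the power of [partner] that the first rate follows, about the charge of the elm run; measure it at two percent of starting material made into target
- target in the cedar run at 40 min, as a share of the starting material charged

I follow one molecule of starting material and ask for its chance of not having become target by 40 min. The elm run gives 0.632 for the exponent Θ, minus the natural logarithm of the share of the charge not made into target. That chance is then exp(−Θ).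

At the same time the oak run gives 0.607 and the maple run 0.741. Read off these readings, each run against the elm run with one charge changed, Θ at that time follows the partner charge with power 0.384 and the starting-material charge with power −0.107. Carried to the cedar charge, these give Θ = 0.889, so I commit to 58.9%.

Is one number enough? Not for the early minutes: in the elm run Θ per minute is 0.00839 min⁻¹ by 1.6 min and 0.0158 min⁻¹ by 40 min, higher. Θ compares flasks at 40 min; it gives me no first-rate orders.

The forecast gives 0.8 for the power in starting material, 0.25 for the power in partner and 58% for the cedar run, a share lower than mine by 0.90 percentage points. It notes: “Two percent conversion (0.003 M) falls inside the lag”.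

The simulation gives 0.74 and 0.30 for these powers about the elm charge, and 56.7% for the cedar run, which is Θ = 0.838 for the cedar run.

    starting material ⇌ intermediate (0.3198 min⁻¹, 0.4164 min⁻¹)
    intermediate + partner → target (1.170 M⁻¹ min⁻¹)
    starting material + partner ⇌ idle substrate-reagent adduct, settled at all times (9.920 M⁻¹)
    2 partner ⇌ idle reagent dimer, settled at all times (101.0 M⁻¹)

Early in the elm run the apparent order in partner is 0.30, above the forecast's 0.25. At its average pace up to 40 min, the maple run's Θ of 0.741 puts target at a quarter of the charge at 15.5 min; the maple run reaches it at 16.3 min.

The readings come from a simulation with made-up constants, noise included.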